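**Compound numbers used throughout** (full list after the steps): 1 methyl vinyl ether; 2 dimethyl squarate; 3 1‑methoxyvinyllithium; 4 carbinol adduct; 5 silylated cyclobutenone; 6 dienylketene; 7 cyclohexadienone; 8 ring A phenol; 9 its methoxymethyl ether; 10 aryllithium; 11 aryl methyl ketone; 12–15 ring B aldehyde, benzyl ether, acid, acid chloride; 16 enolate; 17 diketone; 18 phenol diketone; 19 silyl flavone; 20 benzyl flavone; 21 target.

## Analysis of the target

Compound 21 is a flavone: ring A (benzo ring) is fused to ring C (γ‑pyranone), and C2 carries the aryl ring B. It has no stereocentre. The C2–C1' bond is flanked on ring C only by O1 and C3–H, so it rotates freely and no stereochemical element has to be controlled. Ring A is fully substituted: C5, C7 and C8 carry methoxy groups, C6 a free hydroxyl, C8a the ring oxygen O1, and C4a the carbonyl carbon C4. Ring B carries two different ortho oxygens, a free 2'‑hydroxyl and a 6'‑methoxy group, which crowd the C2–C1' bond. Three groups are sensitive: the C6 hydroxyl sits para to O1 and oxidises readily to a quinone, the C5 methoxy group peri to C4=O is the first to be cleaved by Lewis acids, and a free 2'‑hydroxyl can compete with the ring A oxygen whenever ring C is closed or reopened. The difficulty is therefore regiochemical: a hexasubstituted benzene in which one of five contiguous oxygens must stay distinct, without relying on selective methylation or demethylation of a polyphenol. The strategy rests on reading C8a–C8–C7–C6 with their four oxygens as a squaric acid unit and C5–C4a as the two carbons of a vinyl ether. Adding the lithiated vinyl ether to one squarate carbonyl turns that carbon (C6) into a carbinol, chemically distinct from the methoxy‑bearing C7 and C8, and the untouched carbonyl becomes the C8a oxygen.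

## Retrosynthetic reasoning

**21 ⇒ 20.** The last cut is the O–CH2 bond of a benzyl ether on the 2'‑oxygen. This oxygen must stay masked until ring C exists, because a free 2'‑hydroxyl is as well placed as the ring A hydroxyl to close onto the three‑carbon bridge. A benzyl ether survives amide base and hot acidic alcohol and leaves by hydrogenolysis, which should touch nothing else in 20.

**20 ⇒ 17.** Ring C is opened at O1–C2, its only carbon–heteroatom single bond, giving the 1,3‑diketone 17 with O1 as an acetal‑protected phenol and the C6 oxygen as a silyl ether. One acidic medium has to free the phenol (18), close and dehydrate the ring (19) and solvolyse the silyl ether (20). Cutting here keeps ring closure a condensation, so no oxidant comes near the electron‑rich ring A.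

**17 ⇒ 11 + 15.** The C2–C3 bond is cut, separating the methyl ketone 11 (ring A with C3 and C4) from the ring B acid chloride 15. The forward reaction must acylate the lithium enolate 16 on carbon with a doubly ortho‑substituted acid chloride. The cut is convergent and places the two differentiated aromatic rings in separate branches.

**15 ⇒ 14 ⇒ 13 ⇒ 12.** These are functional‑group changes only: acid chloride from acid, acid from aldehyde, benzyl ether from phenol. The purchasable aldehyde 12 already has one free and one methylated ortho oxygen, so ring B needs no selective step.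

**11 ⇒ 9 ⇒ 8.** The C4–C4a bond is cut, removing the acetyl group from the only unsubstituted ring carbon. A Lewis‑acid acylation would endanger the aryl silyl ether and the methoxy group that ends up peri to the carbonyl, so the bond is made through the aryllithium 10. This requires the methoxymethyl ether 9, whose acetal directs metalation to the neighbouring C–H and protects the future O1. It costs one step to install and none to remove, because the ring‑closing acid takes it off.

**8 ⇒ 5.** The strategic cut is the C8a–C4a bond of ring A. Retro‑electrocyclization gives the dienylketene 6, and re‑closing 6 between C8a and C6 gives the cyclobutenone 5. This delivers a benzene ring with five oxygens in which exactly one is free (the future O1) and exactly one carries silicon (the future C6 hydroxyl). The forward reaction needs the four‑membered ring to open with the vinyl group turned toward the ketene, and then ring closure and enolization.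

**5 ⇒ 4 ⇒ 2 + 3 (from 1).** Removing the silyl group and cutting the C5–C6 bond leads to the squarate 2 and the lithiated enol ether 3, made from 1. Compound 2 supplies C8a, C8, C7 and C6, and compound 1 supplies C5 and C4a. Addition to one of two equivalent carbonyls breaks the symmetry of the squarate.

## Alternatives that were turned down

**Alternative 1:** Ring C would be made by inserting C3 into a five‑membered ring. The disconnection removes C3 from the 3‑chloroflavone A1 and leads to the 3‑silyloxy‑2‑arylbenzofuran A2 and a dihalocarbene.
- Forward key step: the carbene adds to the enol ether C2=C3 bond of A2, and the dihalocyclopropane opens with loss of halide and of the silyl group. The new carbon becomes C3, bonded to C2 and C4.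
- In its favour: the crowded C2–C1' bond already exists in A2, no diketone is involved so there is no question of which phenol closes, and carbene ring expansion of silyl enol ethers is established chemistry. Both benzyl ethers and the C3 chlorine could fall in one hydrogenolysis, which is better than the chosen route's separate acid and hydrogenolysis steps.
- Against it: A2 contains the same hexasubstituted ring A with a differentiated C6 oxygen, so the main difficulty is untouched. The tetrasubstituted enol ether is shielded by the 2,6‑disubstituted aryl group and the neighbouring methoxy group, while two electron‑rich arenes and benzylic C–H bonds offer the carbene other targets. 2‑Aryl‑3‑oxygenated benzofurans also autoxidise at C2, and the chlorine costs a reduction.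
- Comparison: the chosen route gives up the late‑stage ring expansion but builds the oxygen pattern of ring A from two simple pieces.

**Alternative 2:** Ring C would be closed at O1–C8a by oxidation. The disconnection leads from the flavone A3 (the 2'‑O‑methoxymethyl ether of the target) to the diketone A4, whose ring A has only four oxygens and a C–H para to the free hydroxyl.
- Forward key step: anodic oxidation of A4 gives a phenoxonium ion, the diketone enol oxygen attacks the para carbon, and proton loss gives A3.
- In its favour: it is the shortest route on paper, it uses the C6 hydroxyl as the activating group instead of protecting it, and it makes the C8a–O bond from a C–H bond. On step economy it is stronger than the chosen route.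
- Against it: A3 is a para‑oxygenated phenol and is more easily oxidised than A4, so over‑oxidation to quinoid products is built into the step. The phenoxonium ion can also be captured at the methoxy‑bearing ortho carbons or by solvent, the diketone enol is itself oxidisable, and the acetal on ring B must survive the acid formed at the anode. A4 still requires a ring with one free hydroxyl among three methoxy groups, so the differentiation problem is moved, not solved.
- Comparison: the chosen route is longer but unveils the oxidation‑sensitive hydroxyl only in the last two steps and needs no chemoselective oxidation.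

**Alternative 3:** Ring B would be built on the finished chromone. The disconnection cuts C1'–C2', C5'–C6' and C2'–C3' of the 6‑O‑benzyl flavone A5 and leads to the 2‑(methoxyethynyl)chromone A6 and cyclobutenone A7.
- Forward key step: A7 opens thermally to the vinylketene A8, which undergoes a two‑plus‑two cycloaddition with the alkynyl ether of A6. The adduct opens and the resulting dienylketene closes to the phenol.
- In its favour: the free 2'‑hydroxyl and the 6'‑methoxy group come out differentiated without a protecting group, and the hindered C2–C1' bond is never made by coupling or acylation. On these two points it is stronger than the chosen route.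
- Against it: the cascade is spent on the easy ring, since the ring B pattern can be bought as aldehyde 12, while ring A of A6 still needs a conventional synthesis with its differentiated C6 oxygen. The alkynyl ether in A6 is conjugated to the chromone carbonyl, which lowers its nucleophilicity toward the ketene and makes it prone to hydration. The chromone C2=C3 bond is a competing two‑electron partner, and A7 is volatile and polymerises.
- Comparison: the last two pericyclic events are the same as in the chosen key step. The chosen route applies them to the ring where they remove the regiochemical problem.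

Key step: step 3

Remark on the chemistry: the target has no stereogenic element, and the carbinol stereocentre of 4 and 5 is erased in step 3, so both are made and used as racemates.

## Route

**Step 1**
Reactants: 1 methyl vinyl ether; 2 dimethyl squarate
Product: 4 4-hydroxy-2,3-dimethoxy-4-(1-methoxyethenyl)cyclobut-2-en-1-one (racemic), via 1-methoxyvinyllithium 3 (not isolated)
Conditions: 1 (excess), t-BuLi, THF, −78 → 0 °C; then add to 2, THF, −78 °C; sat. aq. NH4Cl, −78 °C
Reagents that add atoms: none
Why: α‑Lithiation of the enol ether gives the acyl‑anion equivalent 3, which adds 1,2 to one of the two equivalent ketone carbonyls of 2 (organolithium addition to a squarate ester); the remaining carbonyl is then a vinylogous ester and does not react again at −78 °C. The new carbinol centre forms as a racemate and is destroyed in step 3.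

**Step 2**
Reactants: 4 4-hydroxy-2,3-dimethoxy-4-(1-methoxyethenyl)cyclobut-2-en-1-one
Product: 5 4-[(tert-butyldimethylsilyl)oxy]-2,3-dimethoxy-4-(1-methoxyethenyl)cyclobut-2-en-1-one (racemic)
Conditions: TBSOTf, 2,6-lutidine (excess), CH2Cl2, −78 → 0 °C
Reagents that add atoms: tert-butyldimethylsilyl trifluoromethanesulfonate, CC(C)(C)[Si](C)(C)OS(=O)(=O)C(F)(F)F
Why: Silyl ether formation with a silyl triflate and a hindered pyridine base works on tertiary alcohols that a silyl chloride would leave largely unchanged. The excess base keeps the medium non‑acidic, so the enol ether and the ionisable carbinol should survive.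

**Step 3**
Reactants: 5 4-[(tert-butyldimethylsilyl)oxy]-2,3-dimethoxy-4-(1-methoxyethenyl)cyclobut-2-en-1-one
Product: 8 4-[(tert-butyldimethylsilyl)oxy]-2,3,5-trimethoxyphenol, via dienylketene 6 (not isolated), via cyclohexadienone 7 (not isolated)
Conditions: p-xylene (degassed, 0.02 M), 138 °C, Ar
Reagents that add atoms: none
Why: Heating breaks the C1–C4 bond of 5 in a conrotatory four‑electron electrocyclic opening to the dienylketene 6. The donor oxygen on C4 rotates outward, as oxygen substituents do in cyclobutene openings, which turns the methoxyvinyl group inward and gives the (3Z) geometry in which the ketene carbon and the vinyl CH2 face each other. Ring A then closes by a thermal disrotatory six‑electron electrocyclization that joins these termini (the future C8a and C4a) to give the cyclohexa‑2,4‑dienone 7, and enolization of its CH2 group gives the phenol 8. This is the Moore rearrangement of squarate‑derived 4‑alkenyl‑4‑oxy‑cyclobutenones, known for hydroxy, alkoxy and silyloxy substrates. No stereocentre is formed and the one in 5 is lost. The only selectivity needed is the sense of rotation; any ketene formed with the vinyl group outward cannot cyclize and reverts to 5, so material funnels through 6. Regiochemistry is fixed by connectivity: the silyl group stays on its oxygen, the ketene oxygen becomes the only free hydroxyl, and the single ring hydrogen ends up next to it. Dilution and exclusion of air should suppress ketene dimerization and oxidation of the electron‑rich phenol.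

**Step 4**
Reactants: 8 4-[(tert-butyldimethylsilyl)oxy]-2,3,5-trimethoxyphenol
Product: 9 tert-butyl[2,3,6-trimethoxy-4-(methoxymethoxy)phenoxy]dimethylsilane
Conditions: MOMCl, i-Pr2NEt, CH2Cl2, 0 °C → rt
Reagents that add atoms: chloromethyl methyl ether, COCCl
Why: O‑Alkylation of the phenol by an α‑chloro ether under amine base (acetal protection); the neutral amine avoids a free phenoxide that could shuttle silyl groups between oxygens. The acetal protects the future O1 and directs step 5.

**Step 5**
Reactants: 9 tert-butyl[2,3,6-trimethoxy-4-(methoxymethoxy)phenoxy]dimethylsilane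
Product: 11 1-{3-[(tert-butyldimethylsilyl)oxy]-2,4,5-trimethoxy-6-(methoxymethoxy)phenyl}ethan-1-one, via aryllithium 10 (not isolated)
Conditions: s-BuLi, TMEDA, THF, −78 °C; then MeC(O)N(OMe)Me, −78 → 0 °C; aq. NH4Cl
Reagents that add atoms: N-methoxy-N-methylacetamide, CC(=O)N(C)OC
Why: Directed ortho‑metalation: the only ring hydrogen lies between the acetal oxygen and a methoxy group, both of which coordinate lithium, so deprotonation there should be fast at −78 °C. The aryllithium 10 adds once to the Weinreb amide, whose chelated adduct releases the ketone only on work‑up; the silyl ether is meta to the carbanion, so silicon cannot migrate to carbon.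

**Step 6**
Reactants: 12 2-hydroxy-6-methoxybenzaldehyde
Product: 13 2-(benzyloxy)-6-methoxybenzaldehyde
Conditions: BnBr, K2CO3, DMF, 60 °C
Reagents that add atoms: benzyl bromide, BrCc1ccccc1
Why: Williamson etherification of the only phenol; the aldehyde has no α‑hydrogen and is inert to carbonate.

**Step 7**
Reactants: 13 2-(benzyloxy)-6-methoxybenzaldehyde
Product: 14 2-(benzyloxy)-6-methoxybenzoic acid
Conditions: NaClO2, NaH2PO4, 2-methyl-2-butene, t-BuOH–H2O, rt
Reagents that add atoms: sodium chlorite, [Na+].[O-]Cl=O
Why: Pinnick oxidation of an aromatic aldehyde; the alkene traps the hypochlorous acid formed, so the electron‑rich ring is not chlorinated and the benzyl ether is untouched.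

**Step 8**
Reactants: 14 2-(benzyloxy)-6-methoxybenzoic acid
Product: 15 2-(benzyloxy)-6-methoxybenzoyl chloride
Conditions: (COCl)2, DMF (cat.), CH2Cl2, 0 °C → rt; used crude
Reagents that add atoms: oxalyl chloride, ClC(=O)C(Cl)=O
Why: Acid chloride formation through the Vilsmeier‑type chloroiminium species; the by‑products are gases, so the hindered acid chloride can be used without purification.

**Step 9**
Reactants: 11 1-{3-[(tert-butyldimethylsilyl)oxy]-2,4,5-trimethoxy-6-(methoxymethoxy)phenyl}ethan-1-one; 15 2-(benzyloxy)-6-methoxybenzoyl chloride
Product: 17 1-[2-(benzyloxy)-6-methoxyphenyl]-3-{3-[(tert-butyldimethylsilyl)oxy]-2,4,5-trimethoxy-6-(methoxymethoxy)phenyl}propane-1,3-dione, via lithium enolate 16 (not isolated)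
Conditions: LiN(SiMe3)2 (2.2 equiv), THF, −78 °C; then 15, −78 °C → rt; aq. NH4Cl
Reagents that add atoms: none
Why: Claisen‑type C‑acylation of a methyl ketone lithium enolate by an acid chloride; the second equivalent of base deprotonates the 1,3‑diketone as it forms, which drives the reaction. Any enol ester from O‑acylation should be converted into the same diketonate by acyl transfer to remaining enolate.

**Step 10**
Reactants: 17 1-[2-(benzyloxy)-6-methoxyphenyl]-3-{3-[(tert-butyldimethylsilyl)oxy]-2,4,5-trimethoxy-6-(methoxymethoxy)phenyl}propane-1,3-dione
Product: 20 2-[2-(benzyloxy)-6-methoxyphenyl]-6-hydroxy-5,7,8-trimethoxy-4H-chromen-4-one, via phenol diketone 18 (not isolated), via silyl flavone 19 (not isolated)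
Conditions: conc. aq. HCl, MeOH, 65 °C
Reagents that add atoms: none
Why: Acid cleaves the acetal next to the ketone to give phenol 18, which adds to the ring B carbonyl and loses water (cyclodehydration of an o‑hydroxyaryl 1,3‑diketone, the closing step of the Baker–Venkataraman flavone synthesis) to give 19. Continued acid methanolysis then removes the aryl silyl ether; the benzyl ether is stable to methanolic HCl and keeps the ring B oxygen out of the ring closure.

**Step 11**
Reactants: 20 2-[2-(benzyloxy)-6-methoxyphenyl]-6-hydroxy-5,7,8-trimethoxy-4H-chromen-4-one
Product: 21 6-hydroxy-2-(2-hydroxy-6-methoxyphenyl)-5,7,8-trimethoxy-4H-chromen-4-one (6,2'-dihydroxy-5,7,8,6'-tetramethoxyflavone)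
Conditions: H2 (1 atm), 10% Pd/C, EtOAc–MeOH, rt
Reagents that add atoms: none
Why: Hydrogenolysis of a benzyl aryl ether over palladium; the conjugated C2=C3 bond of the chromone is reduced far more slowly, so the reaction is stopped when 20 is consumed.

## Compound list

1 | methyl vinyl ether (methoxyethene) | COC=C | starting material
2 | dimethyl squarate (3,4-dimethoxycyclobut-3-ene-1,2-dione) | COC1=C(OC)C(=O)C1=O | starting material
3 | (1-methoxyethenyl)lithium | [Li]C(=C)OC | intermediate
4 | 4-hydroxy-2,3-dimethoxy-4-(1-methoxyethenyl)cyclobut-2-en-1-one (racemic) | COC(=C)C1(O)C(OC)=C(OC)C1=O | intermediate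
5 | 4-[(tert-butyldimethylsilyl)oxy]-2,3-dimethoxy-4-(1-methoxyethenyl)cyclobut-2-en-1-one (racemic) | COC(=C)C1(O[Si](C)(C)C(C)(C)C)C(OC)=C(OC)C1=O | intermediate
6 | (3Z)-4-[(tert-butyldimethylsilyl)oxy]-2,3,5-trimethoxyhexa-1,3,5-trien-1-one | O=C=C(OC)/C(OC)=C(\C(OC)=C)O[Si](C)(C)C(C)(C)C | intermediate
7 | 4-[(tert-butyldimethylsilyl)oxy]-2,3,5-trimethoxycyclohexa-2,4-dien-1-one | COC1=C(O[Si](C)(C)C(C)(C)C)C(OC)=C(OC)C(=O)C1 | intermediate
8 | 4-[(tert-butyldimethylsilyl)oxy]-2,3,5-trimethoxyphenol | COc1cc(O)c(OC)c(OC)c1O[Si](C)(C)C(C)(C)C | intermediate
9 | tert-butyl[2,3,6-trimethoxy-4-(methoxymethoxy)phenoxy]dimethylsilane | COCOc1cc(OC)c(O[Si](C)(C)C(C)(C)C)c(OC)c1OC | intermediate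
10 | {3-[(tert-butyldimethylsilyl)oxy]-2,4,5-trimethoxy-6-(methoxymethoxy)phenyl}lithium | [Li]c1c(OCOC)c(OC)c(OC)c(O[Si](C)(C)C(C)(C)C)c1OC | intermediate
11 | 1-{3-[(tert-butyldimethylsilyl)oxy]-2,4,5-trimethoxy-6-(methoxymethoxy)phenyl}ethan-1-one | CC(=O)c1c(OCOC)c(OC)c(OC)c(O[Si](C)(C)C(C)(C)C)c1OC | intermediate
12 | 2-hydroxy-6-methoxybenzaldehyde | COc1cccc(O)c1C=O | starting material
13 | 2-(benzyloxy)-6-methoxybenzaldehyde | COc1cccc(OCc2ccccc2)c1C=O | intermediate
14 | 2-(benzyloxy)-6-methoxybenzoic acid | COc1cccc(OCc2ccccc2)c1C(=O)O | intermediate
15 | 2-(benzyloxy)-6-methoxybenzoyl chloride | COc1cccc(OCc2ccccc2)c1C(Cl)=O | intermediate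
16 | lithium 1-{3-[(tert-butyldimethylsilyl)oxy]-2,4,5-trimethoxy-6-(methoxymethoxy)phenyl}ethen-1-olate | [Li]OC(=C)c1c(OCOC)c(OC)c(OC)c(O[Si](C)(C)C(C)(C)C)c1OC | intermediate
17 | 1-[2-(benzyloxy)-6-methoxyphenyl]-3-{3-[(tert-butyldimethylsilyl)oxy]-2,4,5-trimethoxy-6-(methoxymethoxy)phenyl}propane-1,3-dione | COCOc1c(OC)c(OC)c(O[Si](C)(C)C(C)(C)C)c(OC)c1C(=O)CC(=O)c1c(OC)cccc1OCc1ccccc1 | intermediate
18 | 1-[2-(benzyloxy)-6-methoxyphenyl]-3-{3-[(tert-butyldimethylsilyl)oxy]-6-hydroxy-2,4,5-trimethoxyphenyl}propane-1,3-dione | COc1cccc(OCc2ccccc2)c1C(=O)CC(=O)c1c(O)c(OC)c(OC)c(O[Si](C)(C)C(C)(C)C)c1OC | intermediate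
19 | 2-[2-(benzyloxy)-6-methoxyphenyl]-6-[(tert-butyldimethylsilyl)oxy]-5,7,8-trimethoxy-4H-chromen-4-one | COc1cccc(OCc2ccccc2)c1-c1cc(=O)c2c(OC)c(O[Si](C)(C)C(C)(C)C)c(OC)c(OC)c2o1 | intermediate
20 | 2-[2-(benzyloxy)-6-methoxyphenyl]-6-hydroxy-5,7,8-trimethoxy-4H-chromen-4-one | COc1cccc(OCc2ccccc2)c1-c1cc(=O)c2c(OC)c(O)c(OC)c(OC)c2o1 | intermediate
21 | 6-hydroxy-2-(2-hydroxy-6-methoxyphenyl)-5,7,8-trimethoxy-4H-chromen-4-one | COc1cccc(O)c1-c1cc(=O)c2c(OC)c(O)c(OC)c(OC)c2o1 | target

## Step count and least certain steps

Total: 11 steps. Longest linear sequence: 8 steps (steps 1–5 and 9–11); the ring B branch contributes steps 6–8.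

**Step 3 (key step).** The most likely failure is loss or intermolecular transfer of the silyl group at 138 °C, or air oxidation of the very electron‑rich mono‑silylated hydroquinone during isolation. Either would erase the difference between the two hydroxyls; hydrolysis of the enol ether by adventitious acid before ring opening is a second concern. The fallback sets out from 4 and returns at 18. Thermolysis of the unprotected carbinol 4 in degassed p‑xylene, where the free hydroxyl also rotates outward, should give 2,3,5-trimethoxybenzene-1,4-diol F1, handled under argon. Friedel–Crafts acetylation at its only free position (AcOH, BF3·OEt2, 80 °C) should give 1-(2,5-dihydroxy-3,4,6-trimethoxyphenyl)ethan-1-one F2. In F2 the hydroxyl next to the acetyl group is tied up in a hydrogen bond, so TBSCl and imidazole in DMF should silylate only the other one, giving 1-{3-[(tert-butyldimethylsilyl)oxy]-6-hydroxy-2,4,5-trimethoxyphenyl}ethan-1-one F3. Its dianion (LiN(SiMe3)2, 3 equiv, THF, −78 °C) would be acylated with 15 to give 18, which is then subjected to the conditions of step 10. The differentiation here comes from chelation after acetylation, not from the ring expansion itself.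

**Step 5.** The hindered aryllithium may deprotonate the acetyl donor instead of adding to it, which returns 9, or the alkyllithium may attack silicon. The fallback sets out from 8, returns at 11 and avoids organolithium reagents. Magnesium‑mediated ortho‑formylation of 8 (MgCl2, Et3N, paraformaldehyde, MeCN, reflux) should give 3-[(tert-butyldimethylsilyl)oxy]-6-hydroxy-2,4,5-trimethoxybenzaldehyde F5. Protection with MOMCl and i‑Pr2NEt would give 3-[(tert-butyldimethylsilyl)oxy]-2,4,5-trimethoxy-6-(methoxymethoxy)benzaldehyde F6. Addition of MeMgBr would give racemic 1-{3-[(tert-butyldimethylsilyl)oxy]-2,4,5-trimethoxy-6-(methoxymethoxy)phenyl}ethan-1-ol F7, and Dess–Martin oxidation would give 11.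

**Step 9.** O‑Acylation of the enolate and slow reaction of the doubly ortho‑substituted acid chloride may leave enol ester and unreacted ketone, and the base may consume acid chloride. The fallback sets out from 11 and 13 and returns at 17. The enolate 16 would be added to the aldehyde 13 at −78 °C; an aldehyde is a better electrophile and cannot O‑acylate. This should give racemic 3-[2-(benzyloxy)-6-methoxyphenyl]-1-{3-[(tert-butyldimethylsilyl)oxy]-2,4,5-trimethoxy-6-(methoxymethoxy)phenyl}-3-hydroxypropan-1-one F8, and Dess–Martin oxidation of this β‑hydroxy ketone would give 17.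

**Step 10.** Solvolysis of the aryl silyl ether, flanked by two methoxy groups, may stay incomplete; forcing the acid risks cleaving the benzyl ether, which would let the ring B oxygen compete in ring closure. The fallback sets out from 17 and returns at 20 without any new compound. The operation would be split: TsOH·H2O in MeOH at 40 °C to remove the acetal and close the ring, stopping at 19, followed by fluoride‑induced desilylation of 19 with Bu4NF buffered with AcOH in THF at 0 °C to give 20.

## Further compounds

F1 | step 3 | 2,3,5-trimethoxybenzene-1,4-diol | COc1cc(O)c(OC)c(OC)c1O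
F2 | step 3 | 1-(2,5-dihydroxy-3,4,6-trimethoxyphenyl)ethan-1-one | CC(=O)c1c(O)c(OC)c(OC)c(O)c1OC
F3 | step 3 | 1-{3-[(tert-butyldimethylsilyl)oxy]-6-hydroxy-2,4,5-trimethoxyphenyl}ethan-1-one | CC(=O)c1c(O)c(OC)c(OC)c(O[Si](C)(C)C(C)(C)C)c1OC
F5 | step 5 | 3-[(tert-butyldimethylsilyl)oxy]-6-hydroxy-2,4,5-trimethoxybenzaldehyde | O=Cc1c(O)c(OC)c(OC)c(O[Si](C)(C)C(C)(C)C)c1OC
F6 | step 5 | 3-[(tert-butyldimethylsilyl)oxy]-2,4,5-trimethoxy-6-(methoxymethoxy)benzaldehyde | O=Cc1c(OCOC)c(OC)c(OC)c(O[Si](C)(C)C(C)(C)C)c1OC
F7 | step 5 | 1-{3-[(tert-butyldimethylsilyl)oxy]-2,4,5-trimethoxy-6-(methoxymethoxy)phenyl}ethan-1-ol (racemic) | CC(O)c1c(OCOC)c(OC)c(OC)c(O[Si](C)(C)C(C)(C)C)c1OC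
F8 | step 9 | 3-[2-(benzyloxy)-6-methoxyphenyl]-1-{3-[(tert-butyldimethylsilyl)oxy]-2,4,5-trimethoxy-6-(methoxymethoxy)phenyl}-3-hydroxypropan-1-one (racemic) | COCOc1c(OC)c(OC)c(O[Si](C)(C)C(C)(C)C)c(OC)c1C(=O)CC(O)c1c(OC)cccc1OCc1ccccc1
F0 | step 10 | none | none
A1 | alternative 1 | 6-(benzyloxy)-2-[2-(benzyloxy)-6-methoxyphenyl]-3-chloro-5,7,8-trimethoxy-4H-chromen-4-one | COc1cccc(OCc2ccccc2)c1-c1oc2c(OC)c(OC)c(OCc3ccccc3)c(OC)c2c(=O)c1Cl
A2 | alternative 1 | 5-(benzyloxy)-2-[2-(benzyloxy)-6-methoxyphenyl]-3-[(tert-butyldimethylsilyl)oxy]-4,6,7-trimethoxy-1-benzofuran | COc1cccc(OCc2ccccc2)c1-c1oc2c(OC)c(OC)c(OCc3ccccc3)c(OC)c2c1O[Si](C)(C)C(C)(C)C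
A3 | alternative 2 | 6-hydroxy-5,7,8-trimethoxy-2-[2-methoxy-6-(methoxymethoxy)phenyl]-4H-chromen-4-one | COCOc1cccc(OC)c1-c1cc(=O)c2c(OC)c(O)c(OC)c(OC)c2o1
A4 | alternative 2 | 1-(3-hydroxy-2,4,5-trimethoxyphenyl)-3-[2-methoxy-6-(methoxymethoxy)phenyl]propane-1,3-dione | COCOc1cccc(OC)c1C(=O)CC(=O)c1cc(OC)c(OC)c(O)c1OC
A5 | alternative 3 | 6-(benzyloxy)-2-(2-hydroxy-6-methoxyphenyl)-5,7,8-trimethoxy-4H-chromen-4-one | COc1cccc(O)c1-c1cc(=O)c2c(OC)c(OCc3ccccc3)c(OC)c(OC)c2o1
A6 | alternative 3 | 6-(benzyloxy)-5,7,8-trimethoxy-2-(methoxyethynyl)-4H-chromen-4-one | COC#Cc1cc(=O)c2c(OC)c(OCc3ccccc3)c(OC)c(OC)c2o1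
A7 | alternative 3 | cyclobut-2-en-1-one | O=C1C=CC1
A8 | alternative 3 | buta-1,3-dien-1-one (vinylketene) | O=C=CC=C
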